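At early times, take the main step alone: each incoming ligand turns one starting complex into complex with one exchanged, so this flask's charge of 0.600 equivalents allows 60.0%.

| setting | south-east | north-east | north | flask |
|---|---|---|---|---|
| starting complex | 0.50 M | 0.50 M | 0.25 M | 0.50 M |
| incoming ligand | 0.15 M (fed, over 3.0 h) | 0.22 M (fed, over 3.0 h) | 0.30 M (fed, over 3.0 h) | 0.300 M (fed, over 3.0 h) |
| remark | run made earlier; the fed solution adds 0.10 times the starting volume | run made earlier; the fed solution adds 0.10 times the starting volume | run made earlier; the fed solution adds 0.10 times the starting volume | the fed solution adds 0.10 times the starting volume |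
| time |  |  |  | 50 h |

- south-east (time / h: complex with one exchanged / %, starting complex / %): 1.00: 2.7, 56.8; 2.50: 11.4, 28.2; 8.00: 15.6, 4.4; 20.0: 15.6, 2.2; 48.0: 12.7, 2.2
- north-east (time / h: complex with one exchanged / %, starting complex / %): 1.00: 5.1, 54.1; 2.50: 15.6, 23.2; 8.00: 17.8, 2.1; 20.0: 12.7, 3.1; 48.0: 10.5, 1.3
- north (time / h: complex with one exchanged / %, starting complex / %): 1.00: 6.2, 63.7; 2.50: 20.1, 21.4; 8.00: 20.6, 0.4; 20.0: 14.2, 0; 48.0: 7.7, 2.1

(scatter of a reading: 1 percentage point)

* the moment within 50 h at which there is most complex with one exchanged
* the amount of complex with one exchanged, in percent of the starting complex charged, at that time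
* earliest time at which at least nineteen twentieths of that best amount are there
* latest time at which they still are

- in percentages every species weighs as the starting complex in it: one homo dimer counts as two
- for leaving ligand the idle adduct is counted in
- charges are per starting volume, the dose included; the dosed solution carries all of it
- candidate steps: complex with one exchanged + incoming ligand <-> leaving ligand + complex with two exchanged; starting complex + incoming ligand <-> leaving ligand + complex with one exchanged; leaving ligand + starting complex <-> idle adduct; 2 starting complex -> homo dimer; complex with two exchanged + incoming ligand <-> leaving ligand + complex with three exchanged; complex with three exchanged + incoming ligand <-> leaving ligand + complex with four exchanged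

Now add the losses of starting complex. In the south-east run 95.6% of it has left by 8.00 h, more than that run's ligand could turn over, so the homo dimer or idle adduct step must be taking a large part. Then add further exchange: south-east falls by 2.9 percentage points from 20.0 h to 48.0 h. Treat that slow fall as a small correction and leave it out of the peak.

Reckon the peak as odds, a rough selectivity factor: highest reading over the rest of the charge. South-east gives 0.185 at 0.300 equivalents, and north gives 0.259 at 1.20, which is two doublings higher. Take the square root of their ratio: the doubling gain 1.18, the factor on the odds for each doubling of equivalents, read across these 3.0 h feeds. North also starts at half south-east's c(starting complex), so this gain mixes two changes and is an estimate. For north-east it gives 16.9% against a reading of 17.8%, with a scatter of 1 point. This flask has twice south-east's equivalents, so my odds are 0.219, a peak of 18.0%.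

The forecast expects “a peak just after feed end”: 21% at 3.8 h, above my figure, held from 2.7 h to 5.7 h.

The flask peaks at 18.4% at 3.92 h, and the window asked for runs from 3.00 h to 5.63 h, so the forecast's figures stand within their tolerance. At the best time it also holds 47.9% homo dimer and 24.5% idle adduct. Its odds are 0.226; carried back by the doubling gain to north-east's equivalents, they give 17.3%, beside that run's reading of 17.8%.

    complex with one exchanged + incoming ligand ⇌ leaving ligand + complex with two exchanged (K = 0.260, k = 1.80 × 10⁻⁴ M⁻¹ s⁻¹)
    starting complex + incoming ligand ⇌ leaving ligand + complex with one exchanged (K = 4.90, k = 6.30 × 10⁻⁴ M⁻¹ s⁻¹)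
    leaving ligand + starting complex ⇌ idle adduct, settled at all times (K = 490 M⁻¹)
    2 starting complex → homo dimer (k = 1.80 × 10⁻⁴ M⁻¹ s⁻¹)
    complex with two exchanged + incoming ligand ⇌ leaving ligand + complex with three exchanged (K = 150, k = 1.80 × 10⁻⁴ M⁻¹ s⁻¹)
    complex with three exchanged + incoming ligand ⇌ leaving ligand + complex with four exchanged (K = 4.40, k = 3.90 × 10⁻⁴ M⁻¹ s⁻¹)

For the neighbour with 0.75 M of incoming ligand, 1.50 equiv, the gain from this flask's odds gives 22.0%. The computed best there is 22.4%.

The numbers in the tables are simulated for substances that don't exist, noise included.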